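All constants were drawn at random within sensible limits.

From the earliest minutes, the thing to watch is how far free target stands above its solubility.

    substrate + partner ⇌ target (K1 = 8.0 M⁻¹, k1 = 0.0263 M⁻¹ s⁻¹)
    crystals ⇌ target, rate k2*(cs2 - [target]) while solid is left; crystals form when [target] > cs2 (cs2 = 1.1 mM, k2 = 0.0228 s⁻¹)

| flask | substrate | partner | time |
|---|---|---|---|
| beta | 0.030 M | 0.0800 M | 30 min |
| epsilon | 0.040 M | 0.0800 M | 30 min |
| alpha | 0.060 M | 0.0800 M | 30 min |
| zeta | 0.10 M | 0.0800 M | 30 min |
| eta | 0.15 M | 0.0800 M | 30 min |

- target is meant together with its crystals
- solid, in amounts per volume of the solution: crystals
- the concentration of target that is asked is that of its free form alone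
- "hardly changes" means that all values lie within two and a half points (for a concentration: within two and a half percent of the largest)
- run time (beta): 30 min

* [target] (only what is free in solution) at the end for beta, epsilon, alpha, zeta, eta, in this order
* how that number moves from the first to the last of them (falls all the way / hardly changes / rises all the way / rises, then falls / falls, then rises)

- Follow one molecule of free target above the solubility, taking crystal growth at the same coefficient as dissolving: it joins the crystals at 0.0228 s⁻¹ or falls back to substrate and partner at 0.00329 s⁻¹, so its chance of going back is 12.6 %.
- The fastest rung is this fork, with a lifetime of 0.639 min for that molecule, shorter than the forward half-life of substrate in beta or the run; free target therefore sits in a quasi-steady state.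
- The middle rung is the fall of substrate in beta, with a forward half-life of 5.49 min at partner as charged (pseudo-first-order), and the run holds 5.46 such half-lives; free target, with its shorter lifetime, follows the falling substrate and partner.
- The last rung is the balance that the flask approaches, with target at solubility and the first step level. Let a and b be the fractions of substrate and partner left; then ab approaches the floor, which is 0.0573 for beta.
- The forward rate constant over the sum of both exits from free target is 1.01 M⁻¹, so beta has a lift of 2.42 mM, the carried quantity: the forward rate at full charges divided by the sum of both exits from free target.
- The rule follows: while crystals stand and free target is quasi-steady, free target equals solubility plus lift times (ab minus floor).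
- This reckoning stops there: ab at the end takes the whole run integrated, so it gives a form and no row of its own.
- In eta the lift is 12.1 mM, larger than in beta, but partner is the limiting reagent there, so b can fall far while a stays above 46.7 %.
- The forecast gives 0.00122 M, 0.00127 M, 0.00136 M, 0.00141 M and 0.00125 M, a row that rises, then falls; its drive “drops once substrate is in large excess and consumes the partner quickly”.
- The flasks end at 0.00122 M, 0.00127 M, 0.00137 M, 0.00141 M and 0.00126 M, a row that rises, then falls, as forecast. The readings put the turn at a substrate charge of 0.087 M. Beta keeps 15 % of its substrate and 68 % of its partner, so the lift gives 1.21 mM against 1.22 mM. Eta keeps 49 % and 4.8 %, and its lift, with a floor of 0.0115, gives 1.24 mM against 1.26 mM.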